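The route exploits the cyclohexene ring of the target (numbered as cyclohex-5-ene-1,2,4-tricarboxylic acid: C3 aryl, C6 acrylate arm): its only alkene, C5=C6, adjoins four contiguous stereocentres C1–C4, the pattern of an aminocatalysed aldehyde/activated-olefin/enal cascade. In one operation a silyloxypropanal, a protected caffeic-type 2-nitroacrylate and allyl fumaraldehydate are joined: enamine Michael addition makes C3–C4, nitronate–iminium Michael addition makes C1–C2, and aldol condensation makes C5=C6 of a 6-formylcyclohexene; one (R)-prolinol silyl ether sets C1, C3 and C4. Denitration, Horner–Wadsworth–Emmons attachment of the danshensu ester arm, oxidation and global deallylation complete the synthesis.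

Key step: step 5

Remark: ring atoms of all cyclohexene compounds carry the locants of the target (C1, C2, C4 bear the carboxyl carbons, C3 the aryl ring, C6 the side arm), also where nomenclature rules would number differently. The nitro-bearing carbon C2 of 10–12 is carried as an epimer mixture because step 6 removes the nitro group.

Step 1
Reactants: 1 3,4-dihydroxybenzaldehyde
Product: 2 3,4-bis(allyloxy)benzaldehyde
Conditions: allyl bromide, K2CO3, DMF, 60 °C
Reagents that add atoms: allyl bromide C=CCBr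
Why: Williamson ether synthesis should O-allylate both phenols; the allyl ethers are meant to survive every later step and to fall together with the allyl esters at the end.

Step 2
Reactants: 3 methyl nitroacetate
Product: 4 allyl nitroacetate
Conditions: allyl alcohol (excess), Bu2SnO (cat.), toluene, 90 °C, MeOH distilled off
Reagents that add atoms: allyl alcohol C=CCO
Why: Neutral tin-catalysed transesterification driven by removal of methanol should give the nitroacetate as an ester that zerovalent palladium can cleave later.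

Step 3
Reactants: 2 3,4-bis(allyloxy)benzaldehyde; 4 allyl nitroacetate
Product: 5 allyl 3-[3,4-bis(allyloxy)phenyl]-2-nitroprop-2-enoate (E/Z mixture)
Conditions: TiCl4, N-methylmorpholine, THF, 0 °C to rt
Reagents that add atoms: none
Why: Knoevenagel condensation (TiCl4/amine variant) of an aryl aldehyde with a nitroacetate should give the 2-nitroacrylate; the E/Z mixture is usable because both isomers present the same aryl-bearing carbon and the nitro carbon is later defunctionalised.

Step 4
Reactants: 6 glyoxal (40% in water, excess); 7 allyl (triphenylphosphoranylidene)acetate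
Product: 8 allyl (2E)-4-oxobut-2-enoate
Conditions: CH2Cl2/H2O, rt
Reagents that add atoms: none
Why: Mono-Wittig olefination of glyoxal with a stabilised ylide should give the E-configured fumaraldehydate, the excess of dialdehyde suppressing double olefination.

Step 5
Reactants: 9 3-[(tert-butyldimethylsilyl)oxy]propanal; 5 allyl 3-[3,4-bis(allyloxy)phenyl]-2-nitroprop-2-enoate; 8 allyl (2E)-4-oxobut-2-enoate
Product: 12 diallyl (1S,3R,4R)-3-[3,4-bis(allyloxy)phenyl]-4-{[(tert-butyldimethylsilyl)oxy]methyl}-6-formyl-2-nitrocyclohex-5-ene-1,2-dicarboxylate (both C2 epimers), via Michael adduct 10 (not isolated), via dialdehyde 11 (not isolated)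
Conditions: (R)-2-[diphenyl(trimethylsilyloxy)methyl]pyrrolidine (20 mol%), toluene, 0 °C to rt
Reagents that add atoms: none
Why: The catalyst condenses with 9 to an E-enamine that adds through its unshielded face to nitroacrylate 5 (Michael addition, C3–C4 bond, adduct 10); the nitronate of 10 then adds to the iminium ion formed from the same catalyst and enal 8, at the ester-bearing carbon beta to the iminium (Michael addition, C1–C2 bond), and the resulting enamine of 11 attacks the first aldehyde carbon in an intramolecular aldol reaction whose dehydration creates the C5=C6 double bond. The closest known reaction is the amine-catalysed aldehyde/nitroalkene/enal Michael–Michael–aldol condensation cascade, which is also known with 2-cyano-3-arylacrylates that give a quaternary carbon as here. The carbocycle closes in the aldol step by a 6-(enolexo)-exo-trig attack of the enamine carbon C6 on the aldehyde carbon C5. C4 and C3 should be set in the first Michael addition by the catalyst (its diphenyl(silyloxy)methyl group blocks one enamine face and the synclinal approach of the nitroalkene gives the syn adduct, trans on the ring), C1 by the same catalyst shielding one face of the iminium ion, while C2 forms as an epimer mixture that step 6 erases. The step needs chemoselectivity (9 as the only enamine donor, 5 attacked before 8), which the far higher electrophilicity of the nitroacrylate, the absence of enolisable hydrogens in 8 and the masking of the future C4 carboxyl group as a silyl ether (so the aldehyde of 10 is not a 1,3-dicarbonyl enol) should secure; the (R)-catalyst is chosen because the (S)-catalyst is known to give the mirror-image sense in both Michael steps.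

Step 6
Reactants: 12 diallyl (1S,3R,4R)-3-[3,4-bis(allyloxy)phenyl]-4-{[(tert-butyldimethylsilyl)oxy]methyl}-6-formyl-2-nitrocyclohex-5-ene-1,2-dicarboxylate
Product: 13 diallyl (1R,2R,3S,4R)-3-[3,4-bis(allyloxy)phenyl]-4-{[(tert-butyldimethylsilyl)oxy]methyl}-6-formylcyclohex-5-ene-1,2-dicarboxylate
Conditions: Bu3SnH, AIBN (cat.), toluene, 80 °C
Reagents that add atoms: none
Why: Radical chain denitration of the tertiary alpha-nitro ester; the planar ester-stabilised C2 radical from either epimer should take hydrogen axially on the face anti to the pseudoaxial C1 ester, leaving the C2 ester equatorial (trans to the aryl group, cis to the C1 ester), which is also the more stable epimer.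

Step 7
Reactants: 14 sodium (2R)-3-(3,4-dihydroxyphenyl)-2-hydroxypropanoate (sodium danshensu)
Product: 15 allyl (2R)-3-[3,4-bis(allyloxy)phenyl]-2-hydroxypropanoate
Conditions: allyl bromide (3.5 equiv), K2CO3, DMF, rt
Reagents that add atoms: allyl bromide C=CCBr
Why: Williamson-type O-alkylation of the carboxylate and both phenoxides under mild carbonate conditions should leave the secondary alcohol and the (R) centre untouched.

Step 8
Reactants: 15 allyl (2R)-3-[3,4-bis(allyloxy)phenyl]-2-hydroxypropanoate; 16 (diethoxyphosphoryl)acetic acid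
Product: 17 allyl (2R)-3-[3,4-bis(allyloxy)phenyl]-2-{[(diethoxyphosphoryl)acetyl]oxy}propanoate
Conditions: DCC, DMAP (cat.), CH2Cl2, 0 °C to rt
Reagents that add atoms: none
Why: Steglich esterification acylates the secondary alcohol without breaking its C–O bond, so the (R) configuration is retained.

Step 9
Reactants: 13 diallyl (1R,2R,3S,4R)-3-[3,4-bis(allyloxy)phenyl]-4-{[(tert-butyldimethylsilyl)oxy]methyl}-6-formylcyclohex-5-ene-1,2-dicarboxylate; 17 allyl (2R)-3-[3,4-bis(allyloxy)phenyl]-2-{[(diethoxyphosphoryl)acetyl]oxy}propanoate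
Product: 18 diallyl (1R,2R,3S,4R)-6-[(1E)-3-({(2R)-1-(allyloxy)-3-[3,4-bis(allyloxy)phenyl]-1-oxopropan-2-yl}oxy)-3-oxoprop-1-en-1-yl]-3-[3,4-bis(allyloxy)phenyl]-4-{[(tert-butyldimethylsilyl)oxy]methyl}cyclohex-5-ene-1,2-dicarboxylate
Conditions: LiCl, iPr2NEt, MeCN, 0 °C to rt
Reagents that add atoms: none
Why: Horner–Wadsworth–Emmons olefination of the enal under LiCl/amine conditions should give the E-acrylate, the weak base being unable to epimerise C1, C2 or the lactate centre.

Step 10
Reactants: 18 diallyl (1R,2R,3S,4R)-6-[(1E)-3-({(2R)-1-(allyloxy)-3-[3,4-bis(allyloxy)phenyl]-1-oxopropan-2-yl}oxy)-3-oxoprop-1-en-1-yl]-3-[3,4-bis(allyloxy)phenyl]-4-{[(tert-butyldimethylsilyl)oxy]methyl}cyclohex-5-ene-1,2-dicarboxylate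
Product: 19 1,2-diallyl 4-hydrogen (1R,2R,3S,4R)-6-[(1E)-3-({(2R)-1-(allyloxy)-3-[3,4-bis(allyloxy)phenyl]-1-oxopropan-2-yl}oxy)-3-oxoprop-1-en-1-yl]-3-[3,4-bis(allyloxy)phenyl]cyclohex-5-ene-1,2,4-tricarboxylate
Conditions: CrO3, H2SO4, H2O, acetone, 0 °C
Reagents that add atoms: water O
Why: Jones oxidation: the acidic medium cleaves the primary silyl ether and hexavalent chromium oxidises the alcohol through the aldehyde hydrate to the acid faster than the beta,gamma-unsaturated aldehyde can enolise, so C4 and the position of the C5=C6 bond should be kept.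

Step 11
Reactants: 19 1,2-diallyl 4-hydrogen (1R,2R,3S,4R)-6-[(1E)-3-({(2R)-1-(allyloxy)-3-[3,4-bis(allyloxy)phenyl]-1-oxopropan-2-yl}oxy)-3-oxoprop-1-en-1-yl]-3-[3,4-bis(allyloxy)phenyl]cyclohex-5-ene-1,2,4-tricarboxylate
Product: 20 (1R,2R,3S,4R)-6-[(1E)-3-{[(1R)-1-carboxy-2-(3,4-dihydroxyphenyl)ethyl]oxy}-3-oxoprop-1-en-1-yl]-3-(3,4-dihydroxyphenyl)cyclohex-5-ene-1,2,4-tricarboxylic acid
Conditions: Pd(PPh3)4 (cat.), morpholine (excess), THF, rt, under argon; then dilute HCl work-up
Reagents that add atoms: none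
Why: Tsuji–Trost deallylation: zerovalent palladium ionises the three allyl esters and four allyl aryl ethers to pi-allyl complexes that morpholine captures, under neutral conditions that should leave the acrylate ester, the diene and all stereocentres untouched.

Compound list
1 | 3,4-dihydroxybenzaldehyde | O=Cc1ccc(O)c(O)c1 | starting material
2 | 3,4-bis(allyloxy)benzaldehyde | O=Cc1ccc(OCC=C)c(OCC=C)c1 | intermediate
3 | methyl nitroacetate | COC(=O)C[N+](=O)[O-] | starting material
4 | allyl nitroacetate | C=CCOC(=O)C[N+](=O)[O-] | intermediate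
5 | allyl 3-[3,4-bis(allyloxy)phenyl]-2-nitroprop-2-enoate (E/Z mixture) | C=CCOC(=O)C(=Cc1ccc(OCC=C)c(OCC=C)c1)[N+](=O)[O-] | intermediate
6 | glyoxal | O=CC=O | starting material
7 | allyl (triphenylphosphoranylidene)acetate | C=CCOC(=O)C=P(c1ccccc1)(c1ccccc1)c1ccccc1 | starting material
8 | allyl (2E)-4-oxobut-2-enoate | O=C/C=C/C(=O)OCC=C | intermediate
9 | 3-[(tert-butyldimethylsilyl)oxy]propanal | O=CCCO[Si](C)(C)C(C)(C)C | starting material
10 | allyl (3R,4R)-3-[3,4-bis(allyloxy)phenyl]-5-[(tert-butyldimethylsilyl)oxy]-4-formyl-2-nitropentanoate (both C2 epimers) | O=C[C@@H](CO[Si](C)(C)C(C)(C)C)[C@H](c1ccc(OCC=C)c(OCC=C)c1)C([N+](=O)[O-])C(=O)OCC=C | intermediate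
11 | diallyl (3S)-2-{(1R,2R)-1-[3,4-bis(allyloxy)phenyl]-3-[(tert-butyldimethylsilyl)oxy]-2-formylpropyl}-2-nitro-3-(2-oxoethyl)butanedioate (both C2 epimers) | O=C[C@@H](CO[Si](C)(C)C(C)(C)C)[C@H](c1ccc(OCC=C)c(OCC=C)c1)C([N+](=O)[O-])(C(=O)OCC=C)[C@H](CC=O)C(=O)OCC=C | intermediate
12 | diallyl (1S,3R,4R)-3-[3,4-bis(allyloxy)phenyl]-4-{[(tert-butyldimethylsilyl)oxy]methyl}-6-formyl-2-nitrocyclohex-5-ene-1,2-dicarboxylate (both C2 epimers) | O=CC1=C[C@@H](CO[Si](C)(C)C(C)(C)C)[C@H](c2ccc(OCC=C)c(OCC=C)c2)C([N+](=O)[O-])(C(=O)OCC=C)[C@H]1C(=O)OCC=C | intermediate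
13 | diallyl (1R,2R,3S,4R)-3-[3,4-bis(allyloxy)phenyl]-4-{[(tert-butyldimethylsilyl)oxy]methyl}-6-formylcyclohex-5-ene-1,2-dicarboxylate | O=CC1=C[C@@H](CO[Si](C)(C)C(C)(C)C)[C@H](c2ccc(OCC=C)c(OCC=C)c2)[C@@H](C(=O)OCC=C)[C@H]1C(=O)OCC=C | intermediate
14 | sodium (2R)-3-(3,4-dihydroxyphenyl)-2-hydroxypropanoate | O[C@H](Cc1ccc(O)c(O)c1)C(=O)[O-].[Na+] | starting material
15 | allyl (2R)-3-[3,4-bis(allyloxy)phenyl]-2-hydroxypropanoate | O[C@H](Cc1ccc(OCC=C)c(OCC=C)c1)C(=O)OCC=C | intermediate
16 | (diethoxyphosphoryl)acetic acid | OC(=O)CP(=O)(OCC)OCC | starting material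
17 | allyl (2R)-3-[3,4-bis(allyloxy)phenyl]-2-{[(diethoxyphosphoryl)acetyl]oxy}propanoate | CCOP(=O)(OCC)CC(=O)O[C@H](Cc1ccc(OCC=C)c(OCC=C)c1)C(=O)OCC=C | intermediate
18 | diallyl (1R,2R,3S,4R)-6-[(1E)-3-({(2R)-1-(allyloxy)-3-[3,4-bis(allyloxy)phenyl]-1-oxopropan-2-yl}oxy)-3-oxoprop-1-en-1-yl]-3-[3,4-bis(allyloxy)phenyl]-4-{[(tert-butyldimethylsilyl)oxy]methyl}cyclohex-5-ene-1,2-dicarboxylate | O=C(/C=C/C1=C[C@@H](CO[Si](C)(C)C(C)(C)C)[C@H](c2ccc(OCC=C)c(OCC=C)c2)[C@@H](C(=O)OCC=C)[C@H]1C(=O)OCC=C)O[C@H](Cc1ccc(OCC=C)c(OCC=C)c1)C(=O)OCC=C | intermediate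
19 | 1,2-diallyl 4-hydrogen (1R,2R,3S,4R)-6-[(1E)-3-({(2R)-1-(allyloxy)-3-[3,4-bis(allyloxy)phenyl]-1-oxopropan-2-yl}oxy)-3-oxoprop-1-en-1-yl]-3-[3,4-bis(allyloxy)phenyl]cyclohex-5-ene-1,2,4-tricarboxylate | O=C(/C=C/C1=C[C@@H](C(=O)O)[C@H](c2ccc(OCC=C)c(OCC=C)c2)[C@@H](C(=O)OCC=C)[C@H]1C(=O)OCC=C)O[C@H](Cc1ccc(OCC=C)c(OCC=C)c1)C(=O)OCC=C | intermediate
20 | (1R,2R,3S,4R)-6-[(1E)-3-{[(1R)-1-carboxy-2-(3,4-dihydroxyphenyl)ethyl]oxy}-3-oxoprop-1-en-1-yl]-3-(3,4-dihydroxyphenyl)cyclohex-5-ene-1,2,4-tricarboxylic acid | O=C(/C=C/C1=C[C@@H](C(=O)O)[C@H](c2ccc(O)c(O)c2)[C@@H](C(=O)O)[C@H]1C(=O)O)O[C@H](Cc1ccc(O)c(O)c1)C(=O)O | target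

Total step count: 11. Longest linear sequence: 7 steps (steps 1, 3, 5, 6, 9, 10, 11).

Steps most likely to fail

Step 5: the second Michael addition, which builds a quaternary carbon, may stall at adduct 10, or the very electrophilic nitroacrylate may be consumed by amine addition and oligomerisation. The fallback sets out from 2. Knoevenagel condensation with diallyl malonate (piperidinium acetate, toluene, water removal) should give diallyl 2-[3,4-bis(allyloxy)benzylidene]malonate F1, a milder, symmetrical acceptor. The same amine-catalysed cascade with 9 and 8 (LiOAc as co-base) should then give triallyl (1S,3R,4R)-3-[3,4-bis(allyloxy)phenyl]-4-{[(tert-butyldimethylsilyl)oxy]methyl}-6-formylcyclohex-5-ene-1,2,2-tricarboxylate F2. Krapcho mono-dealkoxycarbonylation (LiCl, H2O, DMSO, 130 °C), which is selective for geminal diesters, removes one ester with equilibrating protonation at C2 and comes back to the route at 13; step 6 is then not needed.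

Step 6: hydrogen transfer may occur from the wrong ring face, or the tin radical may add to the enal instead of propagating the denitration chain. The fallback sets out from 12 and changes the order of events. Horner–Wadsworth–Emmons reaction with 17 (LiCl, iPr2NEt, MeCN) first converts the enal into the less radical-sensitive dienoate, diallyl (1S,3R,4R)-6-[(1E)-3-({(2R)-1-(allyloxy)-3-[3,4-bis(allyloxy)phenyl]-1-oxopropan-2-yl}oxy)-3-oxoprop-1-en-1-yl]-3-[3,4-bis(allyloxy)phenyl]-4-{[(tert-butyldimethylsilyl)oxy]methyl}-2-nitrocyclohex-5-ene-1,2-dicarboxylate F3. Denitration with (Me3Si)3SiH and AIBN in toluene at 80 °C then comes back to the route at 18. At this stage C4 still carries the silyloxymethyl group and is not acidic, so any C2 epimer could be equilibrated with DBU without moving the ring double bond.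

Step 10: the one-pot acidic desilylation and oxidation may cause migration of the C5=C6 bond or epimerisation at C4 through the intermediate aldehyde, or attack on the electron-rich aryl ethers. The fallback sets out from 18 and separates the two events. HF·pyridine in THF at 0 °C should give the primary alcohol, diallyl (1R,2R,3S,4R)-6-[(1E)-3-({(2R)-1-(allyloxy)-3-[3,4-bis(allyloxy)phenyl]-1-oxopropan-2-yl}oxy)-3-oxoprop-1-en-1-yl]-3-[3,4-bis(allyloxy)phenyl]-4-(hydroxymethyl)cyclohex-5-ene-1,2-dicarboxylate F4. Nitroxyl-mediated oxidation (TEMPO cat., PhI(OAc)2, MeCN/H2O, near neutral) then takes it directly to the acid and comes back to the route at 19.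

Further compounds
F1 | step 5 | diallyl 2-[3,4-bis(allyloxy)benzylidene]malonate | C=CCOC(=O)C(=Cc1ccc(OCC=C)c(OCC=C)c1)C(=O)OCC=C
F2 | step 5 | triallyl (1S,3R,4R)-3-[3,4-bis(allyloxy)phenyl]-4-{[(tert-butyldimethylsilyl)oxy]methyl}-6-formylcyclohex-5-ene-1,2,2-tricarboxylate | O=CC1=C[C@@H](CO[Si](C)(C)C(C)(C)C)[C@H](c2ccc(OCC=C)c(OCC=C)c2)C(C(=O)OCC=C)(C(=O)OCC=C)[C@H]1C(=O)OCC=C
F3 | step 6 | diallyl (1S,3R,4R)-6-[(1E)-3-({(2R)-1-(allyloxy)-3-[3,4-bis(allyloxy)phenyl]-1-oxopropan-2-yl}oxy)-3-oxoprop-1-en-1-yl]-3-[3,4-bis(allyloxy)phenyl]-4-{[(tert-butyldimethylsilyl)oxy]methyl}-2-nitrocyclohex-5-ene-1,2-dicarboxylate (both C2 epimers) | O=C(/C=C/C1=C[C@@H](CO[Si](C)(C)C(C)(C)C)[C@H](c2ccc(OCC=C)c(OCC=C)c2)C([N+](=O)[O-])(C(=O)OCC=C)[C@H]1C(=O)OCC=C)O[C@H](Cc1ccc(OCC=C)c(OCC=C)c1)C(=O)OCC=C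
F4 | step 10 | diallyl (1R,2R,3S,4R)-6-[(1E)-3-({(2R)-1-(allyloxy)-3-[3,4-bis(allyloxy)phenyl]-1-oxopropan-2-yl}oxy)-3-oxoprop-1-en-1-yl]-3-[3,4-bis(allyloxy)phenyl]-4-(hydroxymethyl)cyclohex-5-ene-1,2-dicarboxylate | O=C(/C=C/C1=C[C@@H](CO)[C@H](c2ccc(OCC=C)c(OCC=C)c2)[C@@H](C(=O)OCC=C)[C@H]1C(=O)OCC=C)O[C@H](Cc1ccc(OCC=C)c(OCC=C)c1)C(=O)OCC=C
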